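**Plan**
- Retrosynthesis: the O1–C2(=O) unit of the oxolan-2-one ring is taken out as CO2 by cutting C2–C3 and O1–C5. This works because C3 and C5 are 1,3-related through the stereogenic C4: with C3 and its benzylic carbon raised to an alkyne, C3 becomes a nickel-bound vinyl carbon, and C5 as CH2Cl is the electrophile.
- The aryl alkyne is cut at the aryl–C(sp) bond (Sonogashira) into a 5-bromo-2,3-dihydrobenzofuran and a chloro-alkyne; the dihydrofuran ring is cut at C2–C3 (rhodium carbenoid C–H insertion).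
- Forward: both fragments are built separately and joined; the dihydrobenzofuran ring arises first and the oxolan-2-one ring last, by the CO2 annulation. Hydrogenation then returns C3 and its benzylic carbon to the sp3 level and frees the phenols.
- Stereochemistry: lactone C4 comes from an auxiliary-controlled Evans hydroxymethylation; lactone C3 from hydrogenation followed by base equilibration to the trans lactone; dihydrobenzofuran C2 from the Rh2(R-PTTL)4-catalysed insertion and C3 from base epimerization to trans.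

Key step: step 17

Assumption: Rh2(R-PTTL)4 is taken to induce the (2S) configuration in step 13; should the sense prove opposite, its enantiomer Rh2(S-PTTL)4 is used with nothing else changed.

**Route**

Step 1
Reactants: 1 3-(4-hydroxy-3-methoxyphenyl)propanoic acid
Product: 2 3-[4-(benzyloxy)-3-methoxyphenyl]propanoic acid
Conditions: BnBr, NaOH, EtOH/H2O, reflux; then HCl
Reagents that add atoms: benzyl bromide, BrCc1ccccc1
Why: Williamson ether synthesis on the more nucleophilic phenoxide of the dianion; the aqueous alkali keeps the carboxyl group as the free carboxylate.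

Step 2
Reactants: 2 3-[4-(benzyloxy)-3-methoxyphenyl]propanoic acid; 3 (4R)-4-benzyl-1,3-oxazolidin-2-one
Product: 5 (4R)-4-benzyl-3-{3-[4-(benzyloxy)-3-methoxyphenyl]propanoyl}-1,3-oxazolidin-2-one, via mixed pivalic anhydride 4 (not isolated)
Conditions: PivCl, Et3N, THF, −20 °C; then LiCl, 3, rt
Reagents that add atoms: none
Why: N-acylation of the oxazolidinone through the mixed anhydride, the standard entry to an Evans imide.

Step 3
Reactants: 5 (4R)-4-benzyl-3-{3-[4-(benzyloxy)-3-methoxyphenyl]propanoyl}-1,3-oxazolidin-2-one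
Product: 7 (4R)-4-benzyl-3-[(2S)-2-{[4-(benzyloxy)-3-methoxyphenyl]methyl}-3-hydroxypropanoyl]-1,3-oxazolidin-2-one, via chlorotitanium (Z)-enolate 6 (not isolated)
Conditions: TiCl4, i-Pr2NEt, CH2Cl2, 0 °C; then 1,3,5-trioxane, TiCl4, 0 °C
Reagents that add atoms: 1,3,5-trioxane, C1OCOCO1
Why: Evans alkylation of the chelated titanium (Z)-enolate with a formaldehyde equivalent (hydroxymethylation); the electrophile should enter on the face away from the benzyl group of the auxiliary, which sets the centre that becomes C4 of the lactone.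

Step 4
Reactants: 7 (4R)-4-benzyl-3-[(2S)-2-{[4-(benzyloxy)-3-methoxyphenyl]methyl}-3-hydroxypropanoyl]-1,3-oxazolidin-2-one
Product: 8 (4R)-4-benzyl-3-[(2S)-2-{[4-(benzyloxy)-3-methoxyphenyl]methyl}-3-[(tert-butyldimethylsilyl)oxy]propanoyl]-1,3-oxazolidin-2-one
Conditions: TBSCl, imidazole, DMF, rt
Reagents that add atoms: tert-butyldimethylsilyl chloride, CC(C)(C)[Si](C)(C)Cl
Why: Silylation of the primary alcohol keeps the two CH2O arms distinct before the imide is reduced.

Step 5
Reactants: 8 (4R)-4-benzyl-3-[(2S)-2-{[4-(benzyloxy)-3-methoxyphenyl]methyl}-3-[(tert-butyldimethylsilyl)oxy]propanoyl]-1,3-oxazolidin-2-one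
Product: 9 (2R)-2-{[4-(benzyloxy)-3-methoxyphenyl]methyl}-3-[(tert-butyldimethylsilyl)oxy]propan-1-ol
Conditions: LiBH4, MeOH (1 equiv), THF, 0 °C
Reagents that add atoms: none
Why: Reductive cleavage of the Evans imide to the primary alcohol with release of the auxiliary; the stereocentre is not touched (its descriptor changes by the priority rules only).

Step 6
Reactants: 9 (2R)-2-{[4-(benzyloxy)-3-methoxyphenyl]methyl}-3-[(tert-butyldimethylsilyl)oxy]propan-1-ol
Product: 10 (2S)-2-{[4-(benzyloxy)-3-methoxyphenyl]methyl}-3-[(tert-butyldimethylsilyl)oxy]propanal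
Conditions: Dess–Martin periodinane, CH2Cl2, 0 °C to rt
Reagents that add atoms: none
Why: Dess–Martin oxidation under non-basic conditions should give the alpha-branched aldehyde without epimerization; it is used at once.

Step 7
Reactants: 10 (2S)-2-{[4-(benzyloxy)-3-methoxyphenyl]methyl}-3-[(tert-butyldimethylsilyl)oxy]propanal
Product: 11 tert-butyl{[(2R)-2-{[4-(benzyloxy)-3-methoxyphenyl]methyl}but-3-yn-1-yl]oxy}dimethylsilane
Conditions: dimethyl (1-diazo-2-oxopropyl)phosphonate, K2CO3, MeOH, 0 °C to rt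
Reagents that add atoms: dimethyl (1-diazo-2-oxopropyl)phosphonate, CC(=O)C(=[N+]=[N-])P(=O)(OC)OC
Why: Ohira–Bestmann homologation of the aldehyde to the terminal alkyne, well precedented for alpha-branched beta-silyloxy aldehydes with retention of configuration.

Step 8
Reactants: 11 tert-butyl{[(2R)-2-{[4-(benzyloxy)-3-methoxyphenyl]methyl}but-3-yn-1-yl]oxy}dimethylsilane
Product: 12 (2R)-2-{[4-(benzyloxy)-3-methoxyphenyl]methyl}but-3-yn-1-ol
Conditions: n-Bu4NF, THF, 0 °C to rt
Reagents that add atoms: none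
Why: Fluoride-mediated cleavage of the primary silyl ether.

Step 9
Reactants: 12 (2R)-2-{[4-(benzyloxy)-3-methoxyphenyl]methyl}but-3-yn-1-ol
Product: 13 1-(benzyloxy)-4-[(2R)-2-(chloromethyl)but-3-yn-1-yl]-2-methoxybenzene
Conditions: PPh3, CCl4, CH2Cl2, 40 °C
Reagents that add atoms: carbon tetrachloride, ClC(Cl)(Cl)Cl
Why: Appel chlorination of the primary alcohol installs the leaving group for the key step at a carbon that is not stereogenic.

Step 10
Reactants: 14 4-bromo-2-methoxyphenol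
Product: 15 4-bromo-2-iodo-6-methoxyphenol
Conditions: N-iodosuccinimide, TsOH·H2O (cat.), MeCN, rt
Reagents that add atoms: N-iodosuccinimide, O=C1CCC(=O)N1I
Why: Electrophilic aromatic iodination directed by the hydroxyl group to its only free ortho position, the para position being blocked by bromine.

Step 11
Reactants: 15 4-bromo-2-iodo-6-methoxyphenol; 16 [4-(benzyloxy)-3-methoxyphenyl]methanol
Product: 17 2-{[4-(benzyloxy)-3-methoxyphenyl]methoxy}-5-bromo-1-iodo-3-methoxybenzene
Conditions: PPh3, DIAD, THF, 0 °C to rt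
Reagents that add atoms: none
Why: Mitsunobu etherification of an acidic phenol with a primary benzylic alcohol.

Step 12
Reactants: 17 2-{[4-(benzyloxy)-3-methoxyphenyl]methoxy}-5-bromo-1-iodo-3-methoxybenzene; 18 ethyl diazoacetate
Product: 19 ethyl 2-(2-{[4-(benzyloxy)-3-methoxyphenyl]methoxy}-5-bromo-3-methoxyphenyl)-2-diazoacetate
Conditions: Pd(PPh3)4 (5 mol%), Ag2CO3 (0.5 equiv), Et3N, toluene, rt
Reagents that add atoms: none
Why: Palladium-catalysed cross-coupling of an aryl iodide with the C–H bond of ethyl diazoacetate with retention of the diazo group; at room temperature the C–I bond should react in preference to the C–Br bond.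

Step 13
Reactants: 19 ethyl 2-(2-{[4-(benzyloxy)-3-methoxyphenyl]methoxy}-5-bromo-3-methoxyphenyl)-2-diazoacetate
Product: 20 ethyl (2S,3R)-2-[4-(benzyloxy)-3-methoxyphenyl]-5-bromo-7-methoxy-2,3-dihydro-1-benzofuran-3-carboxylate (cis)
Conditions: Rh2(R-PTTL)4 (1 mol%), toluene, −60 °C
Reagents that add atoms: none
Why: Intramolecular 1,5 C–H insertion of the donor/acceptor rhodium carbenoid into the ether-activated benzylic C–H bond closes the dihydrofuran ring; the chiral carboxylate ligands of dirhodium tetrakis[N-phthaloyl-(R)-tert-leucinate] select the enantiotopic hydrogen and so set C2, and the cis ester is the expected kinetic product.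

Step 14
Reactants: 20 ethyl (2S,3R)-2-[4-(benzyloxy)-3-methoxyphenyl]-5-bromo-7-methoxy-2,3-dihydro-1-benzofuran-3-carboxylate
Product: 21 ethyl (2S,3S)-2-[4-(benzyloxy)-3-methoxyphenyl]-5-bromo-7-methoxy-2,3-dihydro-1-benzofuran-3-carboxylate (trans)
Conditions: NaOEt (0.2 equiv), EtOH, rt
Reagents that add atoms: none
Why: Base-mediated epimerization at C3 through the ester enolate under thermodynamic control; the 2,3-trans isomer is the more stable one, and C2 is not affected.

Step 15
Reactants: 21 ethyl (2S,3S)-2-[4-(benzyloxy)-3-methoxyphenyl]-5-bromo-7-methoxy-2,3-dihydro-1-benzofuran-3-carboxylate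
Product: 22 [(2S,3R)-2-[4-(benzyloxy)-3-methoxyphenyl]-5-bromo-7-methoxy-2,3-dihydro-1-benzofuran-3-yl]methanol
Conditions: LiBH4, THF/MeOH, 0 °C to rt
Reagents that add atoms: none
Why: Hydride reduction of the ester to the primary alcohol; the aryl bromide and the benzyl ethers should be inert.

Step 16
Reactants: 22 [(2S,3R)-2-[4-(benzyloxy)-3-methoxyphenyl]-5-bromo-7-methoxy-2,3-dihydro-1-benzofuran-3-yl]methanol; 13 1-(benzyloxy)-4-[(2R)-2-(chloromethyl)but-3-yn-1-yl]-2-methoxybenzene
Product: 23 {(2S,3R)-2-[4-(benzyloxy)-3-methoxyphenyl]-5-[(3R)-4-[4-(benzyloxy)-3-methoxyphenyl]-3-(chloromethyl)but-1-yn-1-yl]-7-methoxy-2,3-dihydro-1-benzofuran-3-yl}methanol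
Conditions: PdCl2(PhCN)2 (3 mol%), P(t-Bu)3 (6 mol%), CuI (2 mol%), i-Pr2NH, dioxane, rt
Reagents that add atoms: none
Why: Sonogashira coupling of an electron-rich aryl bromide at room temperature with a bulky electron-rich phosphine; the primary alkyl chloride and the free alcohol should not interfere.

Step 17
Reactants: 23 {(2S,3R)-2-[4-(benzyloxy)-3-methoxyphenyl]-5-[(3R)-4-[4-(benzyloxy)-3-methoxyphenyl]-3-(chloromethyl)but-1-yn-1-yl]-7-methoxy-2,3-dihydro-1-benzofuran-3-yl}methanol
Product: 25 (3E,4R)-3-({(2S,3R)-2-[4-(benzyloxy)-3-methoxyphenyl]-3-(hydroxymethyl)-7-methoxy-2,3-dihydro-1-benzofuran-5-yl}methylidene)-4-{[4-(benzyloxy)-3-methoxyphenyl]methyl}oxolan-2-one, via ethylzinc (E)-acrylate 24 (not isolated)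
Conditions: Ni(cod)2 (5 mol%), CsF (1 equiv), Et2Zn (4 equiv, one taken up by the free hydroxyl), CO2 (1 atm), MeCN, 60 °C; then n-Bu4NI (20 mol%), 80 °C; aq. HCl
Reagents that add atoms: carbon dioxide, O=C=O
Why: Proposed new method: oxidative cyclization of the alkyne and CO2 at zerovalent nickel should give an oxanickelacyclopentenone with the aryl-bearing carbon on nickel and the new carboxyl carbon on C3, after which transmetalation with Et2Zn, beta-hydride elimination (loss of ethylene) and C–H reductive elimination release the zinc (E)-acrylate 24 by net syn hydrocarboxylation, and the carboxylate oxygen then displaces the primary chloride at C5. The closest known reaction types are the Ni(cod)2/Et2Zn hydrocarboxylation of aryl alkyl alkynes with CO2 and the nickel-catalysed alkylative carboxylation of homopropargylic alcohols that ends in alpha-alkylidene-gamma-butyrolactones; new here is that both lactone oxygens come from CO2 and that the ring closes by O-alkylation, so that the whole is a formal (3+2) annulation of CO2 across C3 and C5. The oxolan-2-one ring closes in the 5-exo-tet mode. No new stereocentre arises: C4 lies between the two reacting carbons and takes part in neither bond, so it is carried through unchanged, and the syn addition fixes the (E) geometry, which is erased again in step 18. The step needs C–C bond formation at the alkyl-bearing and not at the aryl-bearing alkyne carbon, which the aryl group secures by favouring the nickel–carbon bond at its own carbon, and it needs the C–Cl bond to outlast zerovalent nickel, Et2Zn and fluoride until the carboxylate exists, which an unactivated primary chloride in the absence of a donor ligand should do. The iodide is added only after CO2 uptake so that the Finkelstein-assisted ring closure cannot start before the carboxylation.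

Step 18
Reactants: 25 (3E,4R)-3-({(2S,3R)-2-[4-(benzyloxy)-3-methoxyphenyl]-3-(hydroxymethyl)-7-methoxy-2,3-dihydro-1-benzofuran-5-yl}methylidene)-4-{[4-(benzyloxy)-3-methoxyphenyl]methyl}oxolan-2-one
Product: 26 (3S,4R)-4-[(4-hydroxy-3-methoxyphenyl)methyl]-3-{[(2S,3R)-2-(4-hydroxy-3-methoxyphenyl)-3-(hydroxymethyl)-7-methoxy-2,3-dihydro-1-benzofuran-5-yl]methyl}oxolan-2-one (cis lactone, carried on together with any trans epimer formed)
Conditions: H2 (1 atm), Pd/C (10% palladium on carbon), EtOAc/MeOH, rt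
Reagents that add atoms: none
Why: Heterogeneous hydrogenation of the conjugated exocyclic alkene with hydrogenolysis of the two aryl benzyl ethers; hydrogen should arrive on the face away from the C4 benzyl group, so the cis (3S) epimer is expected to predominate and is corrected in step 19.

Step 19
Reactants: 26 (3S,4R)-4-[(4-hydroxy-3-methoxyphenyl)methyl]-3-{[(2S,3R)-2-(4-hydroxy-3-methoxyphenyl)-3-(hydroxymethyl)-7-methoxy-2,3-dihydro-1-benzofuran-5-yl]methyl}oxolan-2-one
Product: 27 isolappaol A, (3R,4R)-4-[(4-hydroxy-3-methoxyphenyl)methyl]-3-{[(2S,3R)-2-(4-hydroxy-3-methoxyphenyl)-3-(hydroxymethyl)-7-methoxy-2,3-dihydro-1-benzofuran-5-yl]methyl}oxolan-2-one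
Conditions: NaOMe (6 equiv), MeOH, 40 °C; then 1 M HCl, rt
Reagents that add atoms: none
Why: Base-mediated epimerization at C3 through the lactone enolate under thermodynamic control; the trans-3,4-dibenzyl oxolan-2-one is the more stable epimer, so equilibration should set C3 as (R), and the acidic work-up returns the neutral lactone.

**Compound list**

1 | 3-(4-hydroxy-3-methoxyphenyl)propanoic acid | COc1cc(CCC(=O)O)ccc1O | starting material
2 | 3-[4-(benzyloxy)-3-methoxyphenyl]propanoic acid | COc1cc(CCC(=O)O)ccc1OCc1ccccc1 | intermediate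
3 | (4R)-4-benzyl-1,3-oxazolidin-2-one | O=C1N[C@H](Cc2ccccc2)CO1 | starting material
4 | 3-[4-(benzyloxy)-3-methoxyphenyl]propanoic pivalic anhydride | COc1cc(CCC(=O)OC(=O)C(C)(C)C)ccc1OCc1ccccc1 | intermediate (not isolated)
5 | (4R)-4-benzyl-3-{3-[4-(benzyloxy)-3-methoxyphenyl]propanoyl}-1,3-oxazolidin-2-one | COc1cc(CCC(=O)N2[C@H](Cc3ccccc3)COC2=O)ccc1OCc1ccccc1 | intermediate
6 | trichlorotitanium (Z)-enolate of 5 | COc1cc(C/C=C(\O[Ti](Cl)(Cl)Cl)N2[C@H](Cc3ccccc3)COC2=O)ccc1OCc1ccccc1 | intermediate (not isolated)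
7 | (4R)-4-benzyl-3-[(2S)-2-{[4-(benzyloxy)-3-methoxyphenyl]methyl}-3-hydroxypropanoyl]-1,3-oxazolidin-2-one | COc1cc(C[C@@H](CO)C(=O)N2[C@H](Cc3ccccc3)COC2=O)ccc1OCc1ccccc1 | intermediate
8 | (4R)-4-benzyl-3-[(2S)-2-{[4-(benzyloxy)-3-methoxyphenyl]methyl}-3-[(tert-butyldimethylsilyl)oxy]propanoyl]-1,3-oxazolidin-2-one | COc1cc(C[C@@H](CO[Si](C)(C)C(C)(C)C)C(=O)N2[C@H](Cc3ccccc3)COC2=O)ccc1OCc1ccccc1 | intermediate
9 | (2R)-2-{[4-(benzyloxy)-3-methoxyphenyl]methyl}-3-[(tert-butyldimethylsilyl)oxy]propan-1-ol | COc1cc(C[C@@H](CO[Si](C)(C)C(C)(C)C)CO)ccc1OCc1ccccc1 | intermediate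
10 | (2S)-2-{[4-(benzyloxy)-3-methoxyphenyl]methyl}-3-[(tert-butyldimethylsilyl)oxy]propanal | COc1cc(C[C@@H](CO[Si](C)(C)C(C)(C)C)C=O)ccc1OCc1ccccc1 | intermediate
11 | tert-butyl{[(2R)-2-{[4-(benzyloxy)-3-methoxyphenyl]methyl}but-3-yn-1-yl]oxy}dimethylsilane | COc1cc(C[C@@H](CO[Si](C)(C)C(C)(C)C)C#C)ccc1OCc1ccccc1 | intermediate
12 | (2R)-2-{[4-(benzyloxy)-3-methoxyphenyl]methyl}but-3-yn-1-ol | COc1cc(C[C@@H](CO)C#C)ccc1OCc1ccccc1 | intermediate
13 | 1-(benzyloxy)-4-[(2R)-2-(chloromethyl)but-3-yn-1-yl]-2-methoxybenzene | COc1cc(C[C@@H](CCl)C#C)ccc1OCc1ccccc1 | intermediate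
14 | 4-bromo-2-methoxyphenol | COc1cc(Br)ccc1O | starting material
15 | 4-bromo-2-iodo-6-methoxyphenol | COc1cc(Br)cc(I)c1O | intermediate
16 | [4-(benzyloxy)-3-methoxyphenyl]methanol | COc1cc(CO)ccc1OCc1ccccc1 | starting material
17 | 2-{[4-(benzyloxy)-3-methoxyphenyl]methoxy}-5-bromo-1-iodo-3-methoxybenzene | COc1cc(COc2c(I)cc(Br)cc2OC)ccc1OCc1ccccc1 | intermediate
18 | ethyl diazoacetate | CCOC(=O)C=[N+]=[N-] | starting material
19 | ethyl 2-(2-{[4-(benzyloxy)-3-methoxyphenyl]methoxy}-5-bromo-3-methoxyphenyl)-2-diazoacetate | CCOC(=O)C(=[N+]=[N-])c1cc(Br)cc(OC)c1OCc1ccc(OCc2ccccc2)c(OC)c1 | intermediate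
20 | ethyl (2S,3R)-2-[4-(benzyloxy)-3-methoxyphenyl]-5-bromo-7-methoxy-2,3-dihydro-1-benzofuran-3-carboxylate (cis) | Brc1cc(OC)c2c(c1)[C@@H](C(=O)OCC)[C@@H](c1ccc(OCc3ccccc3)c(OC)c1)O2 | intermediate
21 | ethyl (2S,3S)-2-[4-(benzyloxy)-3-methoxyphenyl]-5-bromo-7-methoxy-2,3-dihydro-1-benzofuran-3-carboxylate (trans) | Brc1cc(OC)c2c(c1)[C@H](C(=O)OCC)[C@@H](c1ccc(OCc3ccccc3)c(OC)c1)O2 | intermediate
22 | [(2S,3R)-2-[4-(benzyloxy)-3-methoxyphenyl]-5-bromo-7-methoxy-2,3-dihydro-1-benzofuran-3-yl]methanol (trans) | Brc1cc(OC)c2c(c1)[C@H](CO)[C@@H](c1ccc(OCc3ccccc3)c(OC)c1)O2 | intermediate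
23 | {(2S,3R)-2-[4-(benzyloxy)-3-methoxyphenyl]-5-[(3R)-4-[4-(benzyloxy)-3-methoxyphenyl]-3-(chloromethyl)but-1-yn-1-yl]-7-methoxy-2,3-dihydro-1-benzofuran-3-yl}methanol | COc1cc(C[C@@H](CCl)C#Cc2cc(OC)c3c(c2)[C@H](CO)[C@@H](c2ccc(OCc4ccccc4)c(OC)c2)O3)ccc1OCc1ccccc1 | intermediate
24 | ethylzinc (2E)-2-[(2R)-1-[4-(benzyloxy)-3-methoxyphenyl]-3-chloropropan-2-yl]-3-{(2S,3R)-2-[4-(benzyloxy)-3-methoxyphenyl]-3-(hydroxymethyl)-7-methoxy-2,3-dihydro-1-benzofuran-5-yl}prop-2-enoate (hydroxyl drawn free) | COc1cc(C[C@@H](CCl)/C(=C\c2cc(OC)c3c(c2)[C@H](CO)[C@@H](c2ccc(OCc4ccccc4)c(OC)c2)O3)C(=O)O[Zn]CC)ccc1OCc1ccccc1 | intermediate (not isolated)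
25 | (3E,4R)-3-({(2S,3R)-2-[4-(benzyloxy)-3-methoxyphenyl]-3-(hydroxymethyl)-7-methoxy-2,3-dihydro-1-benzofuran-5-yl}methylidene)-4-{[4-(benzyloxy)-3-methoxyphenyl]methyl}oxolan-2-one | COc1cc(C[C@H]2COC(=O)/C2=C/c2cc(OC)c3c(c2)[C@H](CO)[C@@H](c2ccc(OCc4ccccc4)c(OC)c2)O3)ccc1OCc1ccccc1 | intermediate
26 | (3S,4R)-4-[(4-hydroxy-3-methoxyphenyl)methyl]-3-{[(2S,3R)-2-(4-hydroxy-3-methoxyphenyl)-3-(hydroxymethyl)-7-methoxy-2,3-dihydro-1-benzofuran-5-yl]methyl}oxolan-2-one (cis lactone) | COc1cc(C[C@H]2COC(=O)[C@H]2Cc2cc(OC)c3c(c2)[C@H](CO)[C@@H](c2ccc(O)c(OC)c2)O3)ccc1O | intermediate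
27 | isolappaol A, (3R,4R)-4-[(4-hydroxy-3-methoxyphenyl)methyl]-3-{[(2S,3R)-2-(4-hydroxy-3-methoxyphenyl)-3-(hydroxymethyl)-7-methoxy-2,3-dihydro-1-benzofuran-5-yl]methyl}oxolan-2-one | COc1cc(C[C@H]2COC(=O)[C@@H]2Cc2cc(OC)c3c(c2)[C@H](CO)[C@@H](c2ccc(O)c(OC)c2)O3)ccc1O | target

**Step count and risks**

Total step count: 19. Longest linear sequence: 13 steps (steps 1 to 9, then 16 to 19).

Steps most likely to fail:

Step 17 (Proposed new method). The carboxylation may lose its regiocontrol at the hindered alkyne carbon, the alkyl chloride may be consumed by the nickel catalyst or by Et2Zn before the carboxylate exists, or the zinc carboxylate may close the ring too slowly. The fallback uses known chemistry, sets out from alkynol 12 and bromide 22 and comes back to the route at 25. Coupling of 12 with 22 under the conditions of step 16 should give the diol alkyne F1. The established Ni(cod)2/CsF/Et2Zn hydrocarboxylation of aryl alkyl alkynes under CO2, here helped by the homopropargylic hydroxyl group, should then give the hydroxy acid F2. TsOH in toluene closes the lactone by acyl–oxygen bond formation to 25.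

Step 13. The insertion may proceed with insufficient enantioselectivity, or ylide-type pathways of the carbenoid may compete. The fallback sets out from 19 and comes back at 22. Rh2(OAc)4 in CH2Cl2 should give the racemic cis ester F3; NaOH in aqueous EtOH epimerizes and saponifies it to the racemic trans acid F4. Crystallisation of the salt of F4 with 1-phenylethylamine (amine enantiomer chosen so that the salt of the required acid is the less soluble) gives the (2S,3S)-acid F5. BH3·SMe2 reduces F5 to 22.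

Step 18. Hydrogenolysis may go beyond the benzyl ethers and open the benzylic C2–O bond of the dihydrobenzofuran once the para-phenol is free. The fallback sets out from 25 and comes back at 27. NaBH4 with NiCl2·6H2O in MeOH/THF at 0 °C should reduce only the conjugated alkene to the cis bis(benzyl ether) F6 (with some trans epimer). NaOMe in MeOH equilibrates it to the trans bis(benzyl ether) F7. BCl3 with pentamethylbenzene in CH2Cl2 at −78 °C then removes the two benzyl groups without hydrogen to give 27.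

**Further compounds**

F1 | step 17 | {(2S,3R)-2-[4-(benzyloxy)-3-methoxyphenyl]-5-[(3R)-4-[4-(benzyloxy)-3-methoxyphenyl]-3-(hydroxymethyl)but-1-yn-1-yl]-7-methoxy-2,3-dihydro-1-benzofuran-3-yl}methanol | COc1cc(C[C@@H](CO)C#Cc2cc(OC)c3c(c2)[C@H](CO)[C@@H](c2ccc(OCc4ccccc4)c(OC)c2)O3)ccc1OCc1ccccc1
F2 | step 17 | (2E)-2-[(2R)-1-[4-(benzyloxy)-3-methoxyphenyl]-3-hydroxypropan-2-yl]-3-{(2S,3R)-2-[4-(benzyloxy)-3-methoxyphenyl]-3-(hydroxymethyl)-7-methoxy-2,3-dihydro-1-benzofuran-5-yl}prop-2-enoic acid | COc1cc(C[C@@H](CO)/C(=C\c2cc(OC)c3c(c2)[C@H](CO)[C@@H](c2ccc(OCc4ccccc4)c(OC)c2)O3)C(=O)O)ccc1OCc1ccccc1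
F3 | step 13 | racemic ethyl cis-2-[4-(benzyloxy)-3-methoxyphenyl]-5-bromo-7-methoxy-2,3-dihydro-1-benzofuran-3-carboxylate, (2S,3R) and (2R,3S) | Brc1cc(OC)c2c(c1)[C@@H](C(=O)OCC)[C@@H](c1ccc(OCc3ccccc3)c(OC)c1)O2.Brc1cc(OC)c2c(c1)[C@H](C(=O)OCC)[C@H](c1ccc(OCc3ccccc3)c(OC)c1)O2
F4 | step 13 | racemic trans-2-[4-(benzyloxy)-3-methoxyphenyl]-5-bromo-7-methoxy-2,3-dihydro-1-benzofuran-3-carboxylic acid, (2S,3S) and (2R,3R) | Brc1cc(OC)c2c(c1)[C@H](C(=O)O)[C@@H](c1ccc(OCc3ccccc3)c(OC)c1)O2.Brc1cc(OC)c2c(c1)[C@@H](C(=O)O)[C@H](c1ccc(OCc3ccccc3)c(OC)c1)O2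
F5 | step 13 | (2S,3S)-2-[4-(benzyloxy)-3-methoxyphenyl]-5-bromo-7-methoxy-2,3-dihydro-1-benzofuran-3-carboxylic acid | Brc1cc(OC)c2c(c1)[C@H](C(=O)O)[C@@H](c1ccc(OCc3ccccc3)c(OC)c1)O2
F6 | step 18 | (3S,4R)-3-({(2S,3R)-2-[4-(benzyloxy)-3-methoxyphenyl]-3-(hydroxymethyl)-7-methoxy-2,3-dihydro-1-benzofuran-5-yl}methyl)-4-{[4-(benzyloxy)-3-methoxyphenyl]methyl}oxolan-2-one (cis) | COc1cc(C[C@H]2COC(=O)[C@H]2Cc2cc(OC)c3c(c2)[C@H](CO)[C@@H](c2ccc(OCc4ccccc4)c(OC)c2)O3)ccc1OCc1ccccc1
F7 | step 18 | (3R,4R)-3-({(2S,3R)-2-[4-(benzyloxy)-3-methoxyphenyl]-3-(hydroxymethyl)-7-methoxy-2,3-dihydro-1-benzofuran-5-yl}methyl)-4-{[4-(benzyloxy)-3-methoxyphenyl]methyl}oxolan-2-one (trans) | COc1cc(C[C@H]2COC(=O)[C@@H]2Cc2cc(OC)c3c(c2)[C@H](CO)[C@@H](c2ccc(OCc4ccccc4)c(OC)c2)O3)ccc1OCc1ccccc1
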